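**Retrosynthetic overview**

1. Ring A is closed last: metathesis makes C1=C2 after a vinyl group has been added to the C10 ketone and the C10 alkoxide has closed the 19,10-lactone onto the C19 ester.
2. Ring B (C5, C6, C8, C9, C10) is closed through C5–C6, the bond joining the α-carbon of the C10 ketone to the α-carbon of the C7 carboxyl; the strategy rests on this 1,4-dicarbonyl bond, made by oxidising the ketone/ester bis-enolate.
3. The bis-enolate precursor is a C10 ketone made by thioester–organozinc coupling of a C/D thioester with an enantiopure alkyl iodide (C3 and C4 set by Evans aldol and Fráter–Seebach alkylation).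
4. Ring C comes from (S)-cyclohex-3-enecarboxylic acid (C9, C10); an iodolactone bridge C10–O–C12 sets C12, shields one face while quaternary C8 is built by two conjugate additions, and is opened late to the thioester.
5. Ring D is closed by an aldol bond C16–C13 from a C8 acetyl group, then α-methylenation (C17) and reduction (C15); rings form in the order C, D, B, lactone, A.

Key step: step 23

Remarks on the chemistry:
- Gibberellane numbering is used for all intermediates (ring C = C8, C9, C11, C12, C13, C14; ring D adds C15 and C16; C17 is the exocyclic methylene).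
- The C7 carboxyl is carried as its 2-(trimethylsilyl)ethyl ester, the C12 and C13 hydroxyls as triethylsilyl ethers and the C3 and C15 hydroxyls as tert-butyldimethylsilyl ethers, so that one fluoride treatment ends the synthesis.
- Assumption: reagents attack the lactone-bridged bicyclo[3.2.1]octanes on the face anti to the two-atom lactone bridge (steps 3, 6, 8), and hydride attacks the C15 ketone on its exo face (step 14).

**Route**

Step 1
Reactants: 1 (S)-cyclohex-3-ene-1-carboxylic acid
Product: 2 (1S,4S,5S)-4-iodo-6-oxabicyclo[3.2.1]octan-7-one (lactone oxygen on C12 cis to C10; iodine on C13 trans to that oxygen)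
Conditions: I2, KI, NaHCO3, H2O/CH2Cl2, 0 °C → rt
Reagents that add atoms: iodine, [I][I]
Why: Iodolactonisation, in which the carboxylate opens the iodonium ion at C12 in a 5-exo closure, so the lactone oxygen is necessarily cis to C10 (C12 is set from C9) and iodine ends trans at C13.

Step 2
Reactants: 2 iodolactone
Product: 3 (1S,5S)-6-oxabicyclo[3.2.1]oct-3-en-7-one (C13=C14 alkene lactone)
Conditions: DBU, toluene, 80 °C
Reagents that add atoms: none
Why: Base-induced anti-periplanar dehydroiodination removes the C14–H anti to iodine (loss of the C12–H would give a bridgehead alkene) and should give the C13=C14 alkene.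

Step 3
Reactants: 3 alkene lactone
Product: 4 3,4-epoxy-6-oxabicyclo[3.2.1]octan-7-one (C13–C14 epoxide; oxygen anti to the lactone bridge)
Conditions: mCPBA, CH2Cl2, 0 °C → rt
Reagents that add atoms: 3-chloroperoxybenzoic acid, O=C(OO)c1cccc(Cl)c1
Why: Prilezhaev epoxidation should occur on the alkene face anti to the two-atom lactone bridge, the less hindered face of this bicyclo[3.2.1]octene.

Step 4
Reactants: 4 epoxy lactone
Product: 5 4-hydroxy-6-oxabicyclo[3.2.1]oct-2-en-7-one (C13 hydroxyl anti to the lactone bridge; C14=C8 alkene)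
Conditions: Et2Al(tmp) (tmp = 2,2,6,6-tetramethylpiperidide), toluene, 0 °C
Reagents that add atoms: none
Why: Epoxide-to-allylic-alcohol isomerisation by syn β-elimination, in which only the C8–H syn to the epoxide can be removed because elimination toward C12 would give a bridgehead alkene.

Step 5
Reactants: 5 allylic alcohol
Product: 6 6-oxabicyclo[3.2.1]oct-2-ene-4,7-dione (C13 ketone conjugated with C14=C8; lactone intact)
Conditions: Dess–Martin periodinane, CH2Cl2, rt
Reagents that add atoms: none
Why: Dess–Martin oxidation of the secondary allylic alcohol should give the enone without touching the lactone, and C12 cannot enolise because it is a bridgehead.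

Step 6
Reactants: 6 enone lactone
Product: 7 2-allyl-6-oxabicyclo[3.2.1]octane-4,7-dione (allyl on C8 anti to the lactone bridge)
Conditions: allylSiMe3, TiCl4, CH2Cl2, −78 °C
Reagents that add atoms: allyltrimethylsilane, C=CC[Si](C)(C)C
Why: Hosomi–Sakurai conjugate allylation of the TiCl4-activated enone delivers the C6–C7 carbons to C8, whose configuration is erased again in step 7.

Step 7
Reactants: 7 allyl ketone
Product: 9 2-allyl-6-oxabicyclo[3.2.1]oct-2-ene-4,7-dione (C14=C8 enone bearing the allyl group), via trimethylsilyl enol ether 8 (not isolated)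
Conditions: Me3SiOTf, Et3N, CH2Cl2, 0 °C; then Pd(OAc)2 (10 mol %), O2, DMSO, rt
Reagents that add atoms: none
Why: Saegusa–Ito dehydrogenation, in which the ketone can form its enol silane only toward C14 (C12 is a bridgehead) and palladium-mediated β-hydride elimination restores the enone.

Step 8
Reactants: 9 allyl enone
Product: 11 2-allyl-2-isopropenyl-6-oxabicyclo[3.2.1]octane-4,7-dione (isopropenyl anti and allyl syn to the lactone bridge), via trimethylsilyl enol ether 10 (not isolated)
Conditions: isopropenylMgBr, CuBr·SMe2 (20 mol %), Me3SiCl, THF, −78 → −40 °C; then 1 M HCl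
Reagents that add atoms: isopropenylmagnesium bromide, CC(=C)[Mg]Br
Why: Copper-catalysed, Me3SiCl-accelerated conjugate addition should occur axially on the face of C8 anti to the lactone bridge (trans to C10), which sets quaternary C8 with the future C15 anti to C10 and the C6 arm syn to it.

Step 9
Reactants: 11 allyl isopropenyl ketone
Product: 12 keto acid (C8 bears CH2CO2H syn and acetyl anti to the lactone bridge; C13 ketone)
Conditions: RuCl3·xH2O (5 mol %), NaIO4, CCl4/MeCN/H2O, rt
Reagents that add atoms: sodium periodate, [Na+].[O-]I(=O)(=O)=O; water, O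
Why: Ruthenium tetroxide-catalysed oxidative cleavage converts the allyl group to the C6–C7 acetic acid arm and the isopropenyl group to the C15/C16 acetyl group in one operation.

Step 10
Reactants: 12 keto acid
Product: 13 2-(trimethylsilyl)ethyl ester of 12
Conditions: Me3SiCH2CH2OH, DCC, DMAP (cat.), CH2Cl2, 0 °C → rt
Reagents that add atoms: 2-(trimethylsilyl)ethanol, C[Si](C)(C)CCO
Why: Steglich esterification protects the C7 acid as a fluoride-labile ester.

Step 11
Reactants: 13 diketone ester
Product: 14 tricyclic ketol (ring D closed by C16–C13; C13 hydroxyl; C15 ketone; lactone bridge retained)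
Conditions: LiN(iPr)2 (1.1 equiv), THF, −78 → −40 °C; AcOH, −78 °C
Reagents that add atoms: none
Why: Intramolecular aldol addition, in which the methyl-ketone enolate (C16) attacks the C13 ketone from the only face the axial C8 acetyl group can reach (anti to the lactone), closing the bicyclo[3.2.1]octane and setting C13; the other enolates could only close three- or four-membered rings, and addition to the ketone should outrun Claisen attack on the ester at low temperature.

Step 12
Reactants: 14 ketol
Product: 15 bis(triethylsilyl) derivative (C13–OSiEt3; C15 enol silane with C15=C16)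
Conditions: Et3SiOTf (3 equiv), Et3N, CH2Cl2, 0 °C
Reagents that add atoms: triethylsilyl trifluoromethanesulfonate, CC[Si](CC)(CC)OS(=O)(=O)C(F)(F)F
Why: Silyl triflate and amine base silylate the tertiary C13 hydroxyl (blocking retro-aldol cleavage) and convert the C15 ketone to its enol silane, which can form only toward C16 because C8 is quaternary.

Step 13
Reactants: 15 bis(silyl) compound
Product: 18 α-methylene ketone (C16=C17; C15 ketone; C13–OSiEt3), via Mannich base 16 (not isolated), via methiodide 17 (not isolated)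
Conditions: CH2=NMe2+ I− (Eschenmoser's salt), CH2Cl2, rt; then MeI; then DBU, rt
Reagents that add atoms: N,N-dimethylmethyleneiminium iodide, C=[N+](C)C.[I-]
Why: Mannich reaction of the enol silane, N-methylation and Hofmann-type elimination should give the exocyclic enone, which cannot isomerise into the ring because its neighbours are a bridgehead and a ketone.

Step 14
Reactants: 18 enone
Product: 19 15β-allylic alcohol (hydroxyl endo, on the side of C9)
Conditions: NaBH4, CeCl3·7H2O, MeOH, −78 °C
Reagents that add atoms: none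
Why: Luche 1,2-reduction, in which hydride should attack C15 from the exo face because the endo face lies under ring C and is screened by the axial C11 hydrogen, so the hydroxyl ends endo (15β).

Step 15
Reactants: 19 allylic alcohol
Product: 20 15β-tert-butyldimethylsilyl ether (lactone intact)
Conditions: tBuMe2SiOTf, 2,6-lutidine, CH2Cl2, 0 °C → rt
Reagents that add atoms: tert-butyldimethylsilyl trifluoromethanesulfonate, CC(C)(C)[Si](C)(C)OS(=O)(=O)C(F)(F)F
Why: Silyl triflate silylation protects the hindered allylic C15 alcohol.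

Step 16
Reactants: 20 lactone
Product: 21 hydroxy thioester (C10 S-ethyl thioester axial on C9; free 12α-hydroxyl)
Conditions: AlMe3, EtSH, CH2Cl2, 0 °C
Reagents that add atoms: ethanethiol, CCS
Why: Thiolysis with the aluminium thiolate Me2AlSEt should open the strained bridged γ-lactone, a cyclic ester far more electrophilic than the acyclic neopentyl-type C7 ester, leaving C9 and C12 unchanged.

Step 17
Reactants: 21 hydroxy thioester
Product: 22 C/D thioester with 12α-OSiEt3
Conditions: Et3SiOTf, 2,6-lutidine, CH2Cl2, −78 °C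
Reagents that add atoms: triethylsilyl trifluoromethanesulfonate, CC[Si](CC)(CC)OS(=O)(=O)C(F)(F)F
Why: Fast low-temperature silylation of the axial C12 hydroxyl prevents relactonisation onto the syn-axial thioester.

Step 18
Reactants: 23 (R)-4-benzyl-3-propionyloxazolidin-2-one; 24 acrolein
Product: 27 (R)-4-benzyl-3-[(2R,3S)-3-hydroxy-2-methylpent-4-enoyl]oxazolidin-2-one, via boron enolate 25 (not isolated), via boron aldolate 26 (not isolated)
Conditions: Bu2BOTf, iPr2NEt, CH2Cl2, −78 → 0 °C; acrolein, −78 → 0 °C; then H2O2, pH 7 buffer, MeOH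
Reagents that add atoms: none
Why: Evans syn-aldol reaction, in which the (Z)-boron enolate reacts through a Zimmerman–Traxler chair on the face opposite the benzyl group, setting the carbinol centre (future C3) as S.

Step 19
Reactants: 27 aldol adduct
Product: 28 methyl (2R,3S)-3-hydroxy-2-methylpent-4-enoate
Conditions: NaOMe (1.1 equiv), MeOH, 0 °C; then aq. NH4Cl
Reagents that add atoms: sodium methoxide, C[O-].[Na+]
Why: Methanolysis of the exocyclic imide carbonyl gives the methyl ester and returns the auxiliary.

Step 20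
Reactants: 28 hydroxy ester
Product: 30 methyl (2S,3S)-3-hydroxy-2-(iodomethyl)-2-methylpent-4-enoate, via dilithium alkoxide enolate 29 (not isolated)
Conditions: LiN(iPr)2 (2.2 equiv), THF, −78 → −20 °C; then CH2I2, DMPU, −78 °C → rt; then aq. NH4Cl
Reagents that add atoms: diiodomethane, C(I)I
Why: Fráter–Seebach alkylation, in which the electrophile enters the lithium-chelated enolate anti to the carbinol substituent, so the iodomethyl group (C5) ends anti and the methyl group syn to the C3 oxygen, setting quaternary C4 from C3.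

Step 21
Reactants: 30 hydroxy iodide
Product: 31 methyl (2S,3S)-3-[(tert-butyldimethylsilyl)oxy]-2-(iodomethyl)-2-methylpent-4-enoate
Conditions: tBuMe2SiOTf, 2,6-lutidine, CH2Cl2, 0 °C
Reagents that add atoms: tert-butyldimethylsilyl trifluoromethanesulfonate, CC(C)(C)[Si](C)(C)OS(=O)(=O)C(F)(F)F
Why: Standard silylation of the secondary allylic alcohol.

Step 22
Reactants: 31 silyl ether iodide; 22 C/D thioester
Product: 33 C10 ketone (C/D bicycle with the C8 CH2CO2CH2CH2SiMe3 arm and the C9 chain C10(=O)–C5H2–C4(Me)(CO2Me)–C3H(OSiMe2tBu)–CH=CH2), via alkylzinc iodide 32 (not isolated)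
Conditions: 31, Zn dust (activated with Me3SiCl and BrCH2CH2Br), DMA, 40 °C; then 22, PdCl2(PPh3)2 (10 mol %), toluene, rt
Reagents that add atoms: none
Why: Fukuyama coupling, in which zinc inserts into the neopentyl-type iodide (no β-hydrogen) and zerovalent palladium couples the alkylzinc iodide with the thioester to give the ketone directly, conditions that should spare esters, silyl ethers, alkenes and the epimerisable C9–H.

Step 23
Reactants: 33 C10 ketone
Product: 35 ring-B cyclopentanone (C5–C6 bond formed; C4 group α on C5 and C7 ester β on C6), via dilithium bis-enolate 34 (not isolated)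
Conditions: LiN(iPr)2 (2.3 equiv), THF, −78 °C; then Fe(acac)3 (2.2 equiv), −78 °C → rt
Reagents that add atoms: none
Why: Two equivalents of amide base remove one C5 proton beside the C10 ketone and one C6 proton beside the C7 ester, Fe(acac)3 then takes one electron from the resulting dilithium bis-enolate, the α-carbonyl radical is trapped by the neighbouring enolate carbon, and a second electron transfer leaves the 1,4-dicarbonyl C5–C6 bond. The closest known reaction type is the oxidative heterocoupling of ketone and ester lithium enolates by trivalent iron or divalent copper salts, used here intramolecularly. Ring B forms as a cyclopentanone by a 5-exo-trig closure (C5 onto the exocyclic C6=C7 enolate), made easy because the equatorial acetate arm on C8 and the axial acyl group on C9 sit on neighbouring ring-C atoms. At C6 the carboxyl should take the β face, cis to C15, because the α face is screened by C14 and its axial hydrogen, and at C5 the quaternary C4 group then takes the α face, trans to C7. Both new centres lie next to a carbonyl, so a short base equilibration (DBU) should correct a kinetic mixture toward this trans isomer. The selectivity needed is enolisation of the ketone toward C5 and not C9, which the substrate secures because C5 is an accessible methylene whereas C9–H is a tertiary hydrogen beside quaternary C8, while the C19 ester cannot enolise at all since C4 is quaternary.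

Step 24
Reactants: 35 ring-B cyclopentanone
Product: 37 C10-vinyl 19,10-lactone (vinyl β and lactone oxygen α on C10), via magnesium alkoxide 36 (not isolated)
Conditions: CH2=CHMgBr, LaCl3·2LiCl, THF, −78 → 0 °C; then aq. NH4Cl
Reagents that add atoms: vinylmagnesium bromide, C=C[Mg]Br
Why: 1,2-Addition of the vinyl Grignard reagent (LaCl3·2LiCl suppresses enolisation) should occur on the β face of C10, anti to C4 on C5, to C11 on C9 and to the 12α-silyloxy group, and the resulting α-alkoxide, cis to C4, closes the γ-lactone by acyl substitution on the C19 methyl ester.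

Step 25
Reactants: 37 divinyl lactone
Product: 38 fully protected target gibberellin (ring A closed with C1=C2)
Conditions: second-generation Hoveyda–Grubbs catalyst RuCl2(=CH-C6H4-2-OiPr)(H2IMes) (10 mol %), toluene, 80 °C
Reagents that add atoms: none
Why: Ring-closing metathesis of the two vinyl groups, held cis on the γ-lactone at C10 and C4, should close six-membered ring A and release ethylene, while the hindered 1,1-disubstituted C16=C17 methylene should stay out of the reaction.

Step 26
Reactants: 38 protected target gibberellin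
Product: 39 12α,15β-dihydroxygibberellic acid, the target gibberellin
Conditions: Bu4NF (excess), AcOH, THF, rt → 40 °C
Reagents that add atoms: none
Why: Buffered fluoride should cleave the four silyl ethers and fragment the 2-(trimethylsilyl)ethyl ester without hydroxide or strong acid, sparing the sensitive allylic 19,10-lactone.

**Compound list**

1 | (S)-cyclohex-3-ene-1-carboxylic acid | OC(=O)[C@@H]1CC=CCC1 | starting material
2 | (1S,4S,5S)-4-iodo-6-oxabicyclo[3.2.1]octan-7-one | O=C1O[C@H]2C[C@@H]1CC[C@@H]2I | intermediate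
3 | (1S,5S)-6-oxabicyclo[3.2.1]oct-3-en-7-one | O=C1O[C@H]2C[C@@H]1CC=C2 | intermediate
4 | C13–C14 epoxide of 3, oxygen anti to the lactone bridge | O=C1O[C@H]2C[C@@H]1C[C@@H]3O[C@H]23 | intermediate
5 | C13 allylic alcohol (OH anti to the lactone bridge), C14=C8 alkene | O=C1O[C@H]2C[C@@H]1C=C[C@@H]2O | intermediate
6 | enone lactone (C13 ketone, C14=C8) | O=C1O[C@H]2C[C@@H]1C=CC2=O | intermediate
7 | C8-allyl keto lactone (allyl anti to the lactone bridge) | O=C1O[C@H]2C[C@@H]1[C@H](CC=C)CC2=O | intermediate
8 | trimethylsilyl enol ether of 7 | O=C1O[C@H]2C[C@@H]1[C@H](CC=C)C=C2O[Si](C)(C)C | intermediate (not isolated)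
9 | C8-allyl enone lactone | O=C1O[C@H]2C[C@@H]1C(CC=C)=CC2=O | intermediate
10 | trimethylsilyl enol ether of 11 | O=C1O[C@H]2C[C@@H]1[C@](CC=C)(C(C)=C)C=C2O[Si](C)(C)C | intermediate (not isolated)
11 | C8-allyl, C8-isopropenyl keto lactone (isopropenyl anti to the lactone bridge) | O=C1O[C@H]2C[C@@H]1[C@](CC=C)(C(C)=C)CC2=O | intermediate
12 | keto acid (C8: CH2CO2H and acetyl) | O=C1O[C@H]2C[C@@H]1[C@](CC(=O)O)(C(C)=O)CC2=O | intermediate
13 | 2-(trimethylsilyl)ethyl ester of 12 | O=C1O[C@H]2C[C@@H]1[C@](CC(=O)OCC[Si](C)(C)C)(C(C)=O)CC2=O | intermediate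
14 | tricyclic ketol (ring D closed; C13–OH; C15 ketone) | O=C1O[C@H]2C[C@@H]1[C@@]3(CC(=O)OCC[Si](C)(C)C)C[C@]2(O)CC3=O | intermediate
15 | C13–OSiEt3, C15 triethylsilyl enol ether | O=C1O[C@H]2C[C@@H]1[C@@]3(CC(=O)OCC[Si](C)(C)C)C[C@]2(O[Si](CC)(CC)CC)C=C3O[Si](CC)(CC)CC | intermediate
16 | Mannich base (C16–CH2NMe2, C16 configuration undefined) | O=C1O[C@H]2C[C@@H]1[C@@]3(CC(=O)OCC[Si](C)(C)C)C[C@]2(O[Si](CC)(CC)CC)C(CN(C)C)C3=O | intermediate (not isolated)
17 | methiodide of 16 | O=C1O[C@H]2C[C@@H]1[C@@]3(CC(=O)OCC[Si](C)(C)C)C[C@]2(O[Si](CC)(CC)CC)C(C[N+](C)(C)C)C3=O.[I-] | intermediate (not isolated)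
18 | C16=C17 methylene C15 ketone | O=C1O[C@H]2C[C@@H]1[C@@]3(CC(=O)OCC[Si](C)(C)C)C[C@]2(O[Si](CC)(CC)CC)C(=C)C3=O | intermediate
19 | 15β-allylic alcohol | O=C1O[C@H]2C[C@@H]1[C@@]3(CC(=O)OCC[Si](C)(C)C)C[C@]2(O[Si](CC)(CC)CC)C(=C)[C@H]3O | intermediate
20 | 15β-OSiMe2tBu lactone | O=C1O[C@H]2C[C@@H]1[C@@]3(CC(=O)OCC[Si](C)(C)C)C[C@]2(O[Si](CC)(CC)CC)C(=C)[C@H]3O[Si](C)(C)C(C)(C)C | intermediate
21 | C10 S-ethyl thioester with free 12α-OH | C=C1[C@@H](O[Si](C)(C)C(C)(C)C)[C@]2(CC(=O)OCC[Si](C)(C)C)C[C@@]1(O[Si](CC)(CC)CC)[C@@H](O)C[C@H]2C(=O)SCC | intermediate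
22 | C/D thioester, 12α-OSiEt3 | C=C1[C@@H](O[Si](C)(C)C(C)(C)C)[C@]2(CC(=O)OCC[Si](C)(C)C)C[C@@]1(O[Si](CC)(CC)CC)[C@@H](O[Si](CC)(CC)CC)C[C@H]2C(=O)SCC | intermediate
23 | (R)-4-benzyl-3-propionyloxazolidin-2-one | CCC(=O)N1[C@H](Cc2ccccc2)COC1=O | starting material
24 | acrolein | C=CC=O | starting material
25 | (Z)-dibutylboron enolate of 23 | C/C=C(\OB(CCCC)CCCC)N1[C@H](Cc2ccccc2)COC1=O | intermediate (not isolated)
26 | dibutylborinate of 27 | O=C1OC[C@@H](Cc2ccccc2)N1C(=O)[C@H](C)[C@@H](OB(CCCC)CCCC)C=C | intermediate (not isolated)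
27 | (R)-4-benzyl-3-[(2R,3S)-3-hydroxy-2-methylpent-4-enoyl]oxazolidin-2-one | O=C1OC[C@@H](Cc2ccccc2)N1C(=O)[C@H](C)[C@@H](O)C=C | intermediate
28 | methyl (2R,3S)-3-hydroxy-2-methylpent-4-enoate | COC(=O)[C@H](C)[C@@H](O)C=C | intermediate
29 | dilithium alkoxide enolate of 28 | [Li]O[C@@H](C=C)C(C)=C(OC)O[Li] | intermediate (not isolated)
30 | methyl (2S,3S)-3-hydroxy-2-(iodomethyl)-2-methylpent-4-enoate | IC[C@](C)(C(=O)OC)[C@@H](O)C=C | intermediate
31 | methyl (2S,3S)-3-[(tert-butyldimethylsilyl)oxy]-2-(iodomethyl)-2-methylpent-4-enoate | IC[C@](C)(C(=O)OC)[C@@H](O[Si](C)(C)C(C)(C)C)C=C | intermediate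
32 | alkylzinc iodide from 31 | I[Zn]C[C@](C)(C(=O)OC)[C@@H](O[Si](C)(C)C(C)(C)C)C=C | intermediate (not isolated)
33 | C10 ketone (key-step precursor) | C=C1[C@@H](O[Si](C)(C)C(C)(C)C)[C@]2(CC(=O)OCC[Si](C)(C)C)C[C@@]1(O[Si](CC)(CC)CC)[C@@H](O[Si](CC)(CC)CC)C[C@H]2C(=O)C[C@](C)(C(=O)OC)[C@@H](O[Si](C)(C)C(C)(C)C)C=C | intermediate
34 | dilithium bis-enolate of 33 | C=C1[C@@H](O[Si](C)(C)C(C)(C)C)[C@]2(C=C(O[Li])OCC[Si](C)(C)C)C[C@@]1(O[Si](CC)(CC)CC)[C@@H](O[Si](CC)(CC)CC)C[C@H]2C(O[Li])=C[C@](C)(C(=O)OC)[C@@H](O[Si](C)(C)C(C)(C)C)C=C | intermediate (not isolated)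
35 | ring-B cyclopentanone (key-step product) | C=C1[C@@H](O[Si](C)(C)C(C)(C)C)[C@]23C[C@@]1(O[Si](CC)(CC)CC)[C@@H](O[Si](CC)(CC)CC)C[C@H]2C(=O)[C@@H]([C@](C)(C(=O)OC)[C@@H](O[Si](C)(C)C(C)(C)C)C=C)[C@@H]3C(=O)OCC[Si](C)(C)C | intermediate
36 | bromomagnesium C10 alkoxide | C=C1[C@@H](O[Si](C)(C)C(C)(C)C)[C@]23C[C@@]1(O[Si](CC)(CC)CC)[C@@H](O[Si](CC)(CC)CC)C[C@H]2[C@](O[Mg]Br)(C=C)[C@@H]([C@](C)(C(=O)OC)[C@@H](O[Si](C)(C)C(C)(C)C)C=C)[C@@H]3C(=O)OCC[Si](C)(C)C | intermediate (not isolated)
37 | C10-vinyl 19,10-lactone | C=C1[C@@H](O[Si](C)(C)C(C)(C)C)[C@]23C[C@@]1(O[Si](CC)(CC)CC)[C@@H](O[Si](CC)(CC)CC)C[C@H]2[C@@]4(C=C)OC(=O)[C@](C)([C@@H](O[Si](C)(C)C(C)(C)C)C=C)[C@H]4[C@@H]3C(=O)OCC[Si](C)(C)C | intermediate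
38 | protected target gibberellin (3,15-bis-OSiMe2tBu; 12,13-bis-OSiEt3; C7 2-(trimethylsilyl)ethyl ester) | C=C1[C@@H](O[Si](C)(C)C(C)(C)C)[C@]23C[C@@]1(O[Si](CC)(CC)CC)[C@@H](O[Si](CC)(CC)CC)C[C@H]2[C@@]12C=C[C@H](O[Si](C)(C)C(C)(C)C)[C@@](C)(C(=O)O1)[C@H]2[C@@H]3C(=O)OCC[Si](C)(C)C | intermediate
39 | 12α,15β-dihydroxygibberellic acid (the target gibberellin) | C=C1[C@@H](O)[C@]23C[C@@]1(O)[C@@H](O)C[C@H]2[C@@]12C=C[C@H](O)[C@@](C)(C(=O)O1)[C@H]2[C@@H]3C(=O)O | target

**Step count and risks**

Total step count: 26. Longest linear sequence: 22 steps (steps 1–17 and 22–26); the side branch is steps 18–21.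

Steps most likely to fail:

1. Step 23 (oxidative bis-enolate coupling). What may go wrong: intermolecular coupling or proton exchange between the enolates before oxidation, enolisation toward C9 with loss of the C9 configuration, or poor facial selectivity at C5/C6. Fallback, from 33 back to 35: the two carbonyls are first fixed with LiN(iPr)2 and Me3SiCl at −78 °C as the bis(trimethylsilyl) enol ether–ketene acetal F1. F1 is then oxidised with (NH4)2Ce(NO3)6 and NaHCO3 in MeCN at −30 °C. The radical cation of the electron-rich ketene acetal is captured by the enol silane (known oxidative cross-coupling of silyl enol ethers), and loss of both silyl groups gives 35.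

2. Step 22 (thioester–organozinc coupling). What may go wrong: slow oxidative addition and transmetalation at the hindered, α-branched thioester, so that the zinc reagent is protonated or the acyl–palladium species decarbonylates. Fallback, from 20 back to 33: lactone 20 is opened with the aluminium thiolate made from AlMe3 and pyridine-2-thiol to the S-(2-pyridyl) thioester F2. Its 12α-hydroxyl is silylated (Et3SiOTf, 2,6-lutidine) to the silyl ether F3. F3 is joined to iodide 31 by nickel-catalysed reductive cross-electrophile coupling (NiCl2(dme), 4,4'-di-tert-butyl-2,2'-bipyridine, Mn powder, DMA), in which the alkyl radical from 31 is captured by an acyl–nickel species and no organozinc reagent is needed; this gives ketone 33.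

3. Step 24 (vinyl addition and lactonisation). What may go wrong: enolisation of the doubly α-branched cyclopentanone by the Grignard reagent, with epimerisation at C5 or C9, instead of addition. Fallback, from 35 back to 37: the smaller, less basic ethynylmagnesium bromide (with LaCl3·2LiCl) is added; the alkoxide lactonises as before to the C10-ethynyl lactone F4. Semihydrogenation over Lindlar catalyst (Pd/CaCO3 poisoned with Pb(OAc)2, quinoline, H2) then reduces the alkyne to the vinyl group of 37 faster than it touches the alkenes.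

Further compounds
F1 | step 23 | bis(trimethylsilyl) enol ether–ketene acetal of 33 | C=C1[C@@H](O[Si](C)(C)C(C)(C)C)[C@]2(C=C(O[Si](C)(C)C)OCC[Si](C)(C)C)C[C@@]1(O[Si](CC)(CC)CC)[C@@H](O[Si](CC)(CC)CC)C[C@H]2C(O[Si](C)(C)C)=C[C@](C)(C(=O)OC)[C@@H](O[Si](C)(C)C(C)(C)C)C=C
F2 | step 22 | C10 S-(2-pyridyl) thioester with free 12α-OH | C=C1[C@@H](O[Si](C)(C)C(C)(C)C)[C@]2(CC(=O)OCC[Si](C)(C)C)C[C@@]1(O[Si](CC)(CC)CC)[C@@H](O)C[C@H]2C(=O)Sc1ccccn1
F3 | step 22 | 12α-triethylsilyl ether of F2 | C=C1[C@@H](O[Si](C)(C)C(C)(C)C)[C@]2(CC(=O)OCC[Si](C)(C)C)C[C@@]1(O[Si](CC)(CC)CC)[C@@H](O[Si](CC)(CC)CC)C[C@H]2C(=O)Sc1ccccn1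
F4 | step 24 | C10-ethynyl 19,10-lactone | C=C1[C@@H](O[Si](C)(C)C(C)(C)C)[C@]23C[C@@]1(O[Si](CC)(CC)CC)[C@@H](O[Si](CC)(CC)CC)C[C@H]2[C@@]4(C#C)OC(=O)[C@](C)([C@@H](O[Si](C)(C)C(C)(C)C)C=C)[C@H]4[C@@H]3C(=O)OCC[Si](C)(C)C
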